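Its constants are made up; the result is computed.

30.9 is the factor by which the fresh solid substrate goes to homo dimer faster than a full solution can draw it into target.

solid substrate 0.10 M; solid reagent 0.0800 M; time 4.0 min

    2 solid substrate → homo dimer (k1 = 0.193 M⁻¹ s⁻¹)
    solid reagent ⇌ partner, rate k2*(cs2 - [partner]) while solid is left; crystals form when [partner] > cs2 (cs2 = 47 mM, k2 = 0.0425 s⁻¹)
    dissolved substrate + partner → target (k3 = 0.316 M⁻¹ s⁻¹)
    solid substrate ⇌ dissolved substrate, rate k4*(cs4 - [dissolved substrate]) while solid is left; crystals form when [dissolved substrate] > cs4 (cs4 = 8.4 mM, k4 = 0.802 s⁻¹)
    dissolved substrate + target → side product (k5 = 0.324 M⁻¹ s⁻¹)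

- the target standing at 4.0 min, as a percentage of the solid substrate charged
- concentration of dissolved substrate in solution at 4.0 min, in percent of saturation

- a species is counted by the solid substrate in it: one side product or homo dimer counts as two
- a doubled species enters its step squared and goes two at a time
- given per volume of solution although it is solid: solid substrate, solid reagent
- at the start none of the solid reagent is in solution
- at the start none of the solid substrate is in solution
- dissolved substrate means what is dissolved; the solid is not counted in it
- run time (flask): 4.0 min

Does that draw hold steady? Dissolving refills the dissolved substrate in 1.25 s, far faster than the 67.3 s in which partner uses it up, so the dissolved substrate stays near saturation while solid is left. Partner rises with a time constant of 23.5 s, far shorter than the 377 s in which it is used up, so it too comes close to saturation. Target is then made at a steady 0.0749 min⁻¹, as a fraction of the charge.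

Who takes the solid? Homo dimer loss falls with the square of the solid while the draw stays level, so the two meet at the crossing fraction, the part of the charge still solid when homo dimer loss equals the draw: 18.0%. Homo dimer loss, reckoned without the draw, brings the solid there in 1.97 min.

How much target can stand? Open from one partner time constant until 4.0 min, the draw passes 27.0% of the charge, and this hand reckoning stops at that ceiling. The forecast, holding that “the solid is lost quickly”, goes further and lower, to 17.7% (16.5% to 18.8%), with saturation at 33% (27% to 40%).

The flask gives 17.7% of target and 34.6% of saturation, inside both ranges. Its solid substrate passes the crossing fraction between 48.6% at 0.400 min and 10.9% at 2.00 min, when homo dimer already stands at 68.2%, against 69.1% at 4.00 min. In the neighbour flask charged with 0.060 M of solid substrate, the crossing fraction is 30.0% of that smaller charge, and at 4.00 min homo dimer stands at 52.6% and target at 28.3%.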